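**Retrosynthetic overview**

1. The target comes from the fused 2-alkoxyfuran 30 (a 2,3-dihydrofuro[2,3-b]furan) by aqueous acid, which opens the ketene-acetal ring to the butenolide plus the free C11 hydroxyl and removes the 3,19-acetonide.
2. 30 comes from the α-isocyano ester 27 of the C11 homopropargylic alcohol in one operation: isomerisation to a 5-alkoxyoxazole, intramolecular oxazole–alkyne [4+2], loss of acetonitrile. This forms C13–C16 and C14–C15, so the butenolide ring is made last.
3. Enabling feature: the C11 hydroxyl oxygen and the lactone carbonyl carbon C16 are joined through C12–C13 (O–C11–C12–C13–C16). The C11 oxygen can therefore serve as the 5-alkoxy group of the oxazole and as a three-atom tether to the C13≡C14 alkyne; the temporary five-membered ring O–C11–C12–C13–C16 is opened again in the last step.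
4. 27 comes from aldehyde 22 (C11) by propargylation, and 22 from decalin 19. Ring A and ring B are formed together by an epoxide-initiated, allylsilane-terminated cationic bicyclisation of 18, which sets C4, C5, C9 and C10 from the C3 epoxide centre and gives the exocyclic C8=C17 olefin.
5. 18 comes from geraniol: Still–Gennari Z-olefination, Sharpless epoxidation (absolute configuration), acetoacetate dianion alkylation, enol phosphate to allylsilane.

Key step: step 21

**Remarks on the chemistry**

- Labdane numbering is used (C3 carbinol, C4 quaternary, C19 hydroxymethyl, C17 exocyclic methylene, C11 carbinol, C12–C16 side chain and lactone). α/β refer to the usual drawing, in which the C10 methyl of this ent-labdane is α.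
- The alanine-derived stereocentre of 26 and 27 is lost in step 21, so its epimerisation in steps 19–20 is without consequence; one epimer is drawn.

**Route**

Step 1
Reactants: 1 geraniol
Product: 2 geranyl 4-methoxybenzyl ether
Conditions: NaH, 4-methoxybenzyl chloride, n-Bu4NI (cat.), THF/DMF, 0 °C to rt
Reagents that add atoms: 4-methoxybenzyl chloride COc1ccc(CCl)cc1
Why: Williamson etherification of the primary allylic alkoxide, with no stereocentre involved.

Step 2
Reactants: 2 geranyl 4-methoxybenzyl ether
Product: 4 (4E)-6-[(4-methoxybenzyl)oxy]-4-methylhex-4-enal, via epoxide 3 (not isolated)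
Conditions: mCPBA, NaHCO3, CH2Cl2, −20 to 0 °C; then H5IO6, THF/H2O, 0 °C to rt
Reagents that add atoms: 3-chloroperoxybenzoic acid OOC(=O)c1cccc(Cl)c1
Why: Peracid epoxidation should prefer the remote, more electron-rich 6,7-olefin (the 2,3-olefin is deactivated by the allylic oxygen), and periodic acid then hydrolyses the epoxide and cleaves the glycol to the aldehyde (epoxidation followed by glycol cleavage).

Step 3
Reactants: 4 (4E)-6-[(4-methoxybenzyl)oxy]-4-methylhex-4-enal; 5 ethyl 2-[bis(2,2,2-trifluoroethoxy)phosphoryl]propanoate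
Product: 6 ethyl (2Z,6E)-8-[(4-methoxybenzyl)oxy]-2,6-dimethylocta-2,6-dienoate
Conditions: KN(SiMe3)2, 18-crown-6, THF, −78 °C
Reagents that add atoms: none
Why: Still–Gennari variant of the Horner–Wadsworth–Emmons olefination, whose kinetically controlled elimination should give the Z-trisubstituted enoate and so place the future C19 cis to the chain.

Step 4
Reactants: 6 ethyl (2Z,6E)-8-[(4-methoxybenzyl)oxy]-2,6-dimethylocta-2,6-dienoate
Product: 7 (2Z,6E)-8-[(4-methoxybenzyl)oxy]-2,6-dimethylocta-2,6-dien-1-ol
Conditions: i-Bu2AlH, CH2Cl2, −78 °C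
Reagents that add atoms: none
Why: 1,2-reduction of the enoate by the aluminium hydride at low temperature (ester reduction) should leave the olefin geometry and the PMB ether untouched.

Step 5
Reactants: 7 (2Z,6E)-8-[(4-methoxybenzyl)oxy]-2,6-dimethylocta-2,6-dien-1-ol
Product: 8 [(2S,3R)-3-{(3E)-5-[(4-methoxybenzyl)oxy]-3-methylpent-3-en-1-yl}-2-methyloxiran-2-yl]methanol
Conditions: Ti(Oi-Pr)4 (cat.), diethyl L-(+)-tartrate (cat.), t-BuOOH, 4 Å MS, CH2Cl2, −20 °C
Reagents that add atoms: tert-butyl hydroperoxide CC(C)(C)OO
Why: Sharpless asymmetric epoxidation, in which the L-(+)-tartrate complex delivers oxygen to the face of the Z-allylic alcohol that gives the (2S,3R)-epoxy alcohol, fixing C3 as R and leaving the other allylic ether olefin alone.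

Step 6
Reactants: 8 the (2S,3R)-epoxy alcohol
Product: 9 tert-butyldimethylsilyl ether of 8
Conditions: TBSCl, imidazole, CH2Cl2, 0 °C to rt
Reagents that add atoms: tert-butyldimethylsilyl chloride CC(C)(C)[Si](C)(C)Cl
Why: Silylation of the primary alcohol under basic conditions that do not touch the epoxide.

Step 7
Reactants: 9 tert-butyldimethylsilyl ether of 8
Product: 10 (2E)-5-[(2R,3S)-3-({[tert-butyl(dimethyl)silyl]oxy}methyl)-3-methyloxiran-2-yl]-3-methylpent-2-en-1-ol
Conditions: DDQ, CH2Cl2/pH 7 buffer, 0 °C
Reagents that add atoms: none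
Why: Oxidative cleavage of the electron-rich PMB ether by DDQ under buffered conditions should spare the silyl ether, the epoxide and the olefin.

Step 8
Reactants: 10 the epoxy allylic alcohol
Product: 12 tert-butyl{[(2S,3R)-3-[(3E)-5-bromo-3-methylpent-3-en-1-yl]-2-methyloxiran-2-yl]methoxy}dimethylsilane, via mesylate 11 (not isolated)
Conditions: MsCl, Et3N, CH2Cl2, −40 °C; then LiBr, THF, 0 °C
Reagents that add atoms: lithium bromide [Li+].[Br-]; methanesulfonyl chloride CS(=O)(=O)Cl (its atoms stay only in intermediate 11)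
Why: Mesylation and SN2 displacement by bromide at low temperature should keep the trisubstituted epoxide and the E geometry intact.

Step 9
Reactants: 12 the epoxy allylic bromide; 13 methyl acetoacetate
Product: 14 methyl (6E)-9-[(2R,3S)-3-({[tert-butyl(dimethyl)silyl]oxy}methyl)-3-methyloxiran-2-yl]-7-methyl-3-oxonon-6-enoate
Conditions: 13, NaH then n-BuLi, THF, 0 °C; then 12, 0 °C
Reagents that add atoms: none
Why: Alkylation of the acetoacetate dianion at its terminal carbon by SN2 attack on the primary allylic bromide, with the hindered epoxide and silyl ether inert to this soft nucleophile.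

Step 10
Reactants: 14 the β-keto ester
Product: 15 methyl (2Z,6E)-3-[(diethoxyphosphoryl)oxy]-9-[(2R,3S)-3-({[tert-butyl(dimethyl)silyl]oxy}methyl)-3-methyloxiran-2-yl]-7-methylnona-2,6-dienoate
Conditions: NaH, Et2O, 0 °C; then ClP(O)(OEt)2
Reagents that add atoms: diethyl chlorophosphate CCOP(=O)(Cl)OCC
Why: O-phosphorylation of the chelated sodium enolate in ether should give the Z-enol phosphate (phosphate cis to the ester).

Step 11
Reactants: 15 the Z-enol phosphate
Product: 16 methyl (2Z,6E)-9-[(2R,3S)-3-({[tert-butyl(dimethyl)silyl]oxy}methyl)-3-methyloxiran-2-yl]-7-methyl-3-[(trimethylsilyl)methyl]nona-2,6-dienoate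
Conditions: Me3SiCH2MgCl, Ni(acac)2 (cat.), THF, 0 °C to rt
Reagents that add atoms: (trimethylsilyl)methylmagnesium chloride C[Si](C)(C)C[Mg]Cl
Why: Nickel-catalysed Kumada-type coupling of the enol phosphate proceeds with retention of olefin geometry, so CH2SiMe3 ends up cis to the ester and C11 trans to C7.

Step 12
Reactants: 16 the allylsilane ester
Product: 17 (2Z,6E)-9-[(2R,3S)-3-({[tert-butyl(dimethyl)silyl]oxy}methyl)-3-methyloxiran-2-yl]-7-methyl-3-[(trimethylsilyl)methyl]nona-2,6-dien-1-ol
Conditions: i-Bu2AlH, CH2Cl2, −78 °C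
Reagents that add atoms: none
Why: 1,2-reduction of the conjugated ester (ester reduction) turns the deactivated vinylogous α-silyl ester into a nucleophilic allylsilane without opening the protected epoxide at −78 °C.

Step 13
Reactants: 17 the allylsilane alcohol
Product: 18 bis(tert-butyldimethylsilyl) ether of 17
Conditions: TBSCl, imidazole, DMF, 0 °C to rt
Reagents that add atoms: tert-butyldimethylsilyl chloride CC(C)(C)[Si](C)(C)Cl
Why: Silylation under basic conditions protects the primary allylic alcohol and avoids protodesilylation of the allylsilane.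

Step 14
Reactants: 18 the epoxy allylsilane
Product: 19 trans-decalin with 3α-OH (equatorial), 4α-CH2OTBS (axial), 4β-CH3, 5β-H, 10α-CH3, 9β-H, 9α-CH2OTBS and the 8(17)-exocyclic methylene
Conditions: MeAlCl2, CH2Cl2, −78 °C; then Et3N, MeOH/H2O
Reagents that add atoms: none
Why: Lewis-acid opening of the epoxide starts a chair–chair cationic polyene bicyclisation (epoxide-initiated, allylsilane-terminated) in which anti attack at C4 puts the Z-derived CH2OTBS axial, the E C10=C5 olefin gives the trans ring fusion, the allylsilane geometry puts C11 equatorial at C9 and loss of silicon gives only the exocyclic olefin, so that C4, C5, C9 and C10 all follow from the C3 centre set in step 5.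

Step 15
Reactants: 19 the bicyclic bis-silyl ether
Product: 20 triol with 3α-OH, 19-OH and 11-OH
Conditions: n-Bu4NF, THF, rt to 45 °C
Reagents that add atoms: none
Why: Fluoride-mediated desilylation of both primary silyl ethers.

Step 16
Reactants: 20 the triol
Product: 21 3,19-O-isopropylidene acetal of 20 with free 11-OH
Conditions: 2,2-dimethoxypropane, PPTS (cat.), CH2Cl2, rt
Reagents that add atoms: 2,2-dimethoxypropane COC(C)(C)OC
Why: Transketalisation, in which only the 1,3-related equatorial 3-OH and axial C19-OH can close a six-membered dioxane, so the C11 hydroxyl stays free.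

Step 17
Reactants: 21 the acetonide alcohol
Product: 22 3,19-O-isopropylidene C11 aldehyde (formyl group equatorial on C9, 9β-H)
Conditions: Dess–Martin periodinane, NaHCO3, CH2Cl2, 0 °C to rt, used crude
Reagents that add atoms: none
Why: Dess–Martin oxidation under buffered, non-basic conditions should avoid C9 epimerisation and conjugation of this β,γ-unsaturated aldehyde.

Step 18
Reactants: 22 the C11 aldehyde; 23 allenylboronic acid pinacol ester
Product: 24 (11R)-homopropargylic alcohol with the 3,19-acetonide
Conditions: (R)-3,3'-bis(2,4,6-triisopropylphenyl)-1,1'-binaphthyl-2,2'-diyl hydrogen phosphate (cat.), 4 Å MS, toluene, 0 °C to rt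
Reagents that add atoms: none
Why: Brønsted-acid-catalysed propargylboration through a closed six-membered SE2' transition state, in which C11 should be set as R by Felkin–Anh approach anti to the quaternary C10 (carbonyl oxygen gauche to C8, nucleophile passing the small C9–H), with the (R)-catalyst expected to deliver to the same face.

Step 19
Reactants: 24 the (11R)-homopropargylic alcohol; 25 N-formyl-L-alanine
Product: 26 C11 ester of 24 with N-formylalanine
Conditions: EDC·HCl, DMAP, CH2Cl2, 0 °C to rt
Reagents that add atoms: none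
Why: Steglich esterification of the only free hydroxyl, with retention at C11 because its C–O bond is not touched.

Step 20
Reactants: 26 the N-formylalanine ester
Product: 27 C11 2-isocyanopropanoate ester
Conditions: POCl3, Et3N, CH2Cl2, −30 to 0 °C
Reagents that add atoms: none
Why: Standard dehydration of a formamide to an isocyanide under basic conditions that the acetonide, ester and alkyne tolerate.

Step 21
Reactants: 27 the C11 2-isocyanopropanoate ester
Product: 30 3,19-O-isopropylidene 2,3-dihydrofuro[2,3-b]furan (C11 is ring C2 and carries the decalin; furan ring made of C13/C14/C15/O/C16), via oxazole 28 (not isolated), via cycloadduct 29 (not isolated)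
Conditions: n-Bu3N (1 equiv), o-dichlorobenzene (0.01 M, degassed), 150 °C then 180 °C, sealed tube; evaporate, filter through basic alumina
Reagents that add atoms: none
Why: Proposed new method: the amine should reversibly deprotonate the α-isocyano ester and the enolate oxygen should add to the isocyanide carbon to give, after protonation, the 5-alkoxy-4-methyloxazole 28, whose C5 (former ester carbonyl carbon, future C16) and C2 (former isocyanide carbon, future C15) then add as an electron-rich azadiene across the tethered C13≡C14 alkyne, after which retro-[4+2] loss of acetonitrile from the 7-oxa-2-azanorbornadiene 29 makes the sequence irreversible and leaves the furan of 30. The closest known reactions are the amine-mediated thermal isomerisation of α-isocyanoalkanoates to 5-alkoxyoxazoles, the intramolecular oxazole–alkyne Diels–Alder/retro-Diels–Alder furan synthesis, and intramolecular furan Diels–Alder reactions tethered through a heteroatom on the diene carbon; what is new is the tether through the 5-alkoxy oxygen and the one-pot combination. Ring closures: the oxazole by 5-endo-dig attack of oxygen on the isocyanide carbon, then the dihydrofuran ring (O, C11, C12, C13, C16) and the bicyclo[2.2.1] core together in the intramolecular [4+2], while the furan ring arises by cycloreversion and not by a closure. No stereocentre of 30 is created: the two bridgehead centres of 29 are transient and either diastereomer collapses to the same furan, and C11 keeps its configuration because its C–O bond is never broken. Regiochemistry (C13 to C16, C14 to C15) is enforced by the three-atom tether, since the reverse orientation would need a bridged anti-Bredt adduct. Chemoselectivity for the alkyne over the equally close C8=C17 olefin is secured because an olefin adduct would carry a quaternary spiro carbon at C8, could not aromatise and could only revert, whereas the alkyne adduct is drained by loss of acetonitrile.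

Step 22
Reactants: 30 the fused 2-alkoxyfuran
Product: 31 14-deoxy-11-hydroxyandrographolide
Conditions: AcOH/H2O/THF (3:1:1), rt to 40 °C; if needed Et3N (cat.), CH2Cl2, rt
Reagents that add atoms: water O
Why: Ketene-acetal and acetal hydrolysis, in which the 2-alkoxyfuran is protonated at its nucleophilic C15, water adds at C16 and the ortho-acid expels the C11 oxygen to give the conjugated butenolide and the C11 hydroxyl with retention, the same acid removes the acetonide, and any β,γ-unsaturated lactone isomer is brought into conjugation by the amine.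

**Compound list**

1 | geraniol | CC(C)=CCC/C(C)=C/CO | starting material
2 | geranyl 4-methoxybenzyl ether | CC(C)=CCC/C(C)=C/COCc1ccc(OC)cc1 | intermediate
3 | 6,7-epoxygeranyl 4-methoxybenzyl ether (racemic, centre destroyed in the same step) | CC1(C)OC1CC/C(C)=C/COCc1ccc(OC)cc1 | intermediate
4 | (4E)-6-[(4-methoxybenzyl)oxy]-4-methylhex-4-enal | O=CCC/C(C)=C/COCc1ccc(OC)cc1 | intermediate
5 | ethyl 2-[bis(2,2,2-trifluoroethoxy)phosphoryl]propanoate (racemic) | CCOC(=O)C(C)P(=O)(OCC(F)(F)F)OCC(F)(F)F | starting material
6 | ethyl (2Z,6E)-8-[(4-methoxybenzyl)oxy]-2,6-dimethylocta-2,6-dienoate | CCOC(=O)/C(C)=C\CC/C(C)=C/COCc1ccc(OC)cc1 | intermediate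
7 | (2Z,6E)-8-[(4-methoxybenzyl)oxy]-2,6-dimethylocta-2,6-dien-1-ol | OC/C(C)=C\CC/C(C)=C/COCc1ccc(OC)cc1 | intermediate
8 | [(2S,3R)-3-{(3E)-5-[(4-methoxybenzyl)oxy]-3-methylpent-3-en-1-yl}-2-methyloxiran-2-yl]methanol | OC[C@]1(C)O[C@@H]1CC/C(C)=C/COCc1ccc(OC)cc1 | intermediate
9 | tert-butyldimethylsilyl ether of 8 | CC(C)(C)[Si](C)(C)OC[C@]1(C)O[C@@H]1CC/C(C)=C/COCc1ccc(OC)cc1 | intermediate
10 | (2E)-5-[(2R,3S)-3-({[tert-butyl(dimethyl)silyl]oxy}methyl)-3-methyloxiran-2-yl]-3-methylpent-2-en-1-ol | CC(C)(C)[Si](C)(C)OC[C@]1(C)O[C@@H]1CC/C(C)=C/CO | intermediate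
11 | methanesulfonate of 10 | CC(C)(C)[Si](C)(C)OC[C@]1(C)O[C@@H]1CC/C(C)=C/COS(C)(=O)=O | intermediate
12 | tert-butyl{[(2S,3R)-3-[(3E)-5-bromo-3-methylpent-3-en-1-yl]-2-methyloxiran-2-yl]methoxy}dimethylsilane | CC(C)(C)[Si](C)(C)OC[C@]1(C)O[C@@H]1CC/C(C)=C/CBr | intermediate
13 | methyl acetoacetate | CC(=O)CC(=O)OC | starting material
14 | methyl (6E)-9-[(2R,3S)-3-(TBSO-methyl)-3-methyloxiran-2-yl]-7-methyl-3-oxonon-6-enoate | CC(C)(C)[Si](C)(C)OC[C@]1(C)O[C@@H]1CC/C(C)=C/CCC(=O)CC(=O)OC | intermediate
15 | methyl (2Z,6E)-3-[(diethoxyphosphoryl)oxy]-9-[(2R,3S)-3-(TBSO-methyl)-3-methyloxiran-2-yl]-7-methylnona-2,6-dienoate | CC(C)(C)[Si](C)(C)OC[C@]1(C)O[C@@H]1CC/C(C)=C/CC/C(OP(=O)(OCC)OCC)=C/C(=O)OC | intermediate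
16 | methyl (2Z,6E)-9-[(2R,3S)-3-(TBSO-methyl)-3-methyloxiran-2-yl]-7-methyl-3-[(trimethylsilyl)methyl]nona-2,6-dienoate | CC(C)(C)[Si](C)(C)OC[C@]1(C)O[C@@H]1CC/C(C)=C/CC/C(C[Si](C)(C)C)=C/C(=O)OC | intermediate
17 | (2Z,6E)-9-[(2R,3S)-3-(TBSO-methyl)-3-methyloxiran-2-yl]-7-methyl-3-[(trimethylsilyl)methyl]nona-2,6-dien-1-ol | CC(C)(C)[Si](C)(C)OC[C@]1(C)O[C@@H]1CC/C(C)=C/CC/C(C[Si](C)(C)C)=C/CO | intermediate
18 | tert-butyldimethylsilyl ether of 17 (epoxy allylsilane) | CC(C)(C)[Si](C)(C)OC[C@]1(C)O[C@@H]1CC/C(C)=C/CC/C(C[Si](C)(C)C)=C/CO[Si](C)(C)C(C)(C)C | intermediate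
19 | trans-decalin: 3α-OH, 4α-CH2OTBS (axial), 4β-CH3, 5β-H, 10α-CH3, 9α-CH2OTBS, 8(17)-methylene | C=C1CC[C@@H]2[C@](C)(CO[Si](C)(C)C(C)(C)C)[C@H](O)CC[C@@]2(C)[C@@H]1CO[Si](C)(C)C(C)(C)C | intermediate
20 | triol (3α-OH, 19-OH, 11-OH) of the same decalin | C=C1CC[C@@H]2[C@](C)(CO)[C@H](O)CC[C@@]2(C)[C@@H]1CO | intermediate
21 | 3,19-O-isopropylidene acetal of 20, free 11-OH | C=C1CC[C@@H]2[C@](C)(CO3)[C@H](OC3(C)C)CC[C@@]2(C)[C@@H]1CO | intermediate
22 | 3,19-O-isopropylidene C11 aldehyde | C=C1CC[C@@H]2[C@](C)(CO3)[C@H](OC3(C)C)CC[C@@]2(C)[C@@H]1C=O | intermediate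
23 | allenylboronic acid pinacol ester | C=C=CB1OC(C)(C)C(C)(C)O1 | starting material
24 | (11R)-homopropargylic alcohol, 3,19-acetonide | C=C1CC[C@@H]2[C@](C)(CO3)[C@H](OC3(C)C)CC[C@@]2(C)[C@@H]1[C@H](O)CC#C | intermediate
25 | N-formyl-L-alanine | C[C@H](NC=O)C(=O)O | starting material
26 | C11 N-formyl-L-alaninate of 24 | C=C1CC[C@@H]2[C@](C)(CO3)[C@H](OC3(C)C)CC[C@@]2(C)[C@@H]1[C@H](OC(=O)[C@H](C)NC=O)CC#C | intermediate
27 | C11 2-isocyanopropanoate of 24 | C=C1CC[C@@H]2[C@](C)(CO3)[C@H](OC3(C)C)CC[C@@]2(C)[C@@H]1[C@H](OC(=O)[C@H](C)[N+]#[C-])CC#C | intermediate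
28 | 5-alkoxy-4-methyl-1,3-oxazole (alkoxy = C11 oxygen of 24) | C=C1CC[C@@H]2[C@](C)(CO3)[C@H](OC3(C)C)CC[C@@]2(C)[C@@H]1[C@H](Oc4ocnc4C)CC#C | intermediate
29 | tether-fused 7-oxa-2-azabicyclo[2.2.1]hepta-2,5-diene cycloadduct (transient bridgehead centres not specified) | C=C1CC[C@@H]2[C@](C)(CO3)[C@H](OC3(C)C)CC[C@@]2(C)[C@@H]1[C@H]4CC5=CC6N=C(C)C5(O4)O6 | intermediate
30 | 3,19-O-isopropylidene 2,3-dihydrofuro[2,3-b]furan (C11 as ring C2) | C=C1CC[C@@H]2[C@](C)(CO3)[C@H](OC3(C)C)CC[C@@]2(C)[C@@H]1[C@H]4Cc5ccoc5O4 | intermediate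
31 | 14-deoxy-11-hydroxyandrographolide | C=C1CC[C@@H]2[C@](C)(CO)[C@H](O)CC[C@@]2(C)[C@@H]1[C@H](O)CC1=CCOC1=O | target

**Step count and risks**

Total steps: 22. Longest linear sequence: 22 steps (from geraniol).

Steps most likely to fail:

1. Step 21. The intramolecular [4+2] of the unactivated alkyne may be too slow at temperatures the isocyanide survives, so that isocyanide-to-nitrile rearrangement, amine-induced propargyl–allenyl isomerisation or intermolecular reactions of the isocyano enolate take over. The fallback builds the butenolide by known carbonylation chemistry, sets out from 24 and returns at 31. Silylation of 24 (TBSOTf, 2,6-lutidine) should give the C11 silyl ether F1. Deprotonation of the alkyne (n-BuLi, THF, −78 °C) and addition to paraformaldehyde should give the propargylic alcohol F2. Hydroxyl-directed trans-hydroalumination (NaAlH2(OCH2CH2OMe)2, THF) and iodinolysis should give the (Z)-vinyl iodide F3, with iodine on C13 cis to the C15 hydroxymethyl. Palladium-catalysed carbonylative lactonisation (PdCl2(PPh3)2 cat., CO 1 atm, Et3N, THF, 50 °C) should give the protected butenolide F4. Aqueous HF in MeCN then removes the silyl ether and the acetonide to give 31.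

2. Step 14. The silyloxymethyl group lowers the cation-stabilising ability of C4, so epoxide opening may go astray (attack at C3, hydride shift to a carbonyl compound), or the cascade may stop after ring A by proton loss or protodesilylation. The fallback replaces the cationic cascade by an oxidative radical bicyclisation, sets out from 2 and returns at 20.
   - Allylic oxidation of 2 at the E-methyl (SeO2 cat., t-BuOOH, CH2Cl2) should give the (2E,6E)-allylic alcohol F5, and CBr4/PPh3 the allylic bromide F6.
   - Transesterification of ethyl 2-methylacetoacetate with the 8-phenylmenthol enantiomer that delivers the drawn decalin of F9 (DMAP, toluene, reflux) should give the auxiliary β-keto ester F7. Its dianion (NaH, n-BuLi) should be alkylated by F6 to give the polyene β-keto ester F8.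
   - Treatment with Mn(OAc)3·2H2O and Cu(OAc)2·H2O (Yb(OTf)3 additive, CF3CH2OH or AcOH) should give the bicyclic keto ester F9: trans-decalin, ester axial at C4, exocyclic olefin from oxidation of the tertiary radical by divalent copper.
   - The auxiliary is meant to control the absolute sense, by analogy with known 8-phenylmenthyl-directed cyclisations of this type. The sense has to be checked on the first sample.
   - LiAlH4 should reduce the ketone (equatorial alcohol) and the ester (releasing the auxiliary) to the diol F10, and DDQ then removes the PMB group to give 20.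

3. Step 18. Facial selectivity at the hindered, α-branched aldehyde may be poor if substrate and catalyst preferences are weak or opposed, and the aldehyde may conjugate before it reacts. The fallback sets C11 by reduction instead of C–C bond formation, sets out from 24 obtained as a C11 epimer mixture and returns at 24. Dess–Martin oxidation (NaHCO3 buffer, to avoid ynone–allenone isomerisation) should give the β,γ-ynone F11. Corey–Bakshi–Shibata reduction with (S)-2-methyl-CBS-oxazaborolidine and BH3·SMe2 at −40 °C, which treats the decalinyl group as the large and the propargyl group as the small substituent, should then give (11R)-24 under reagent control.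

Further compounds
F1 | step 21 | C11 tert-butyldimethylsilyl ether of 24 | C=C1CC[C@@H]2[C@](C)(CO3)[C@H](OC3(C)C)CC[C@@]2(C)[C@@H]1[C@H](O[Si](C)(C)C(C)(C)C)CC#C
F2 | step 21 | hydroxymethylated alkyne (C15 installed) of F1 | C=C1CC[C@@H]2[C@](C)(CO3)[C@H](OC3(C)C)CC[C@@]2(C)[C@@H]1[C@H](O[Si](C)(C)C(C)(C)C)CC#CCO
F3 | step 21 | (Z)-13-iodo-13-en-15-ol (iodine on C13 cis to C15) | C=C1CC[C@@H]2[C@](C)(CO3)[C@H](OC3(C)C)CC[C@@]2(C)[C@@H]1[C@H](O[Si](C)(C)C(C)(C)C)C/C(I)=C/CO
F4 | step 21 | 11-O-TBS 3,19-O-isopropylidene derivative of 31 | C=C1CC[C@@H]2[C@](C)(CO3)[C@H](OC3(C)C)CC[C@@]2(C)[C@@H]1[C@H](O[Si](C)(C)C(C)(C)C)CC1=CCOC1=O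
F5 | step 14 | (2E,6E)-8-[(4-methoxybenzyl)oxy]-2,6-dimethylocta-2,6-dien-1-ol | OC/C(C)=C/CC/C(C)=C/COCc1ccc(OC)cc1
F6 | step 14 | (2E,6E)-1-bromo-8-[(4-methoxybenzyl)oxy]-2,6-dimethylocta-2,6-diene | BrC/C(C)=C/CC/C(C)=C/COCc1ccc(OC)cc1
F7 | step 14 | 8-phenylmenthyl 2-methyl-3-oxobutanoate (epimers at C2; auxiliary stereocentres left unspecified in the SMILES of F7–F9) | CC(=O)C(C)C(=O)OC1CC(C)CCC1C(C)(C)c1ccccc1
F8 | step 14 | 8-phenylmenthyl (6E,10E)-12-[(4-methoxybenzyl)oxy]-2,6,10-trimethyl-3-oxododeca-6,10-dienoate (epimers at C2) | O=C(OC1CC(C)CCC1C(C)(C)c1ccccc1)C(C)C(=O)CC/C(C)=C/CC/C(C)=C/COCc1ccc(OC)cc1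
F9 | step 14 | bicyclic 3-oxo 4α-carboxylate (8-phenylmenthyl ester), 8(17)-methylene, 9α-CH2OPMB | C=C1CC[C@@H]2[C@](C)(C(=O)OC3CC(C)CCC3C(C)(C)c3ccccc3)C(=O)CC[C@@]2(C)[C@@H]1COCc1ccc(OC)cc1
F10 | step 14 | 11-O-(4-methoxybenzyl) ether of triol 20 | C=C1CC[C@@H]2[C@](C)(CO)[C@H](O)CC[C@@]2(C)[C@@H]1COCc1ccc(OC)cc1
F11 | step 18 | C11 ketone (β,γ-ynone) of 24 | C=C1CC[C@@H]2[C@](C)(CO3)[C@H](OC3(C)C)CC[C@@]2(C)[C@@H]1C(=O)CC#C
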